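## Structural features

The target is a cis-fused 1,2,3,4,4a,9b-hexahydrodibenzofuran (benzene ring C5a–C9a, dihydrofuran ring O5/C4a/C9b/C9a/C5a, cyclohexane ring C1–C4/C4a/C9b) spanned by a 20-membered ansa ring. The bridge runs from the quaternary carbon C9b through a Z-acrylamide, a spermidine chain (amide N, four CH2, amine N5, three CH2, amide N) and a second Z-acrylamide to C8 of the arene, para to O5. There are three stereocentres: quaternary C9b (S), its neighbour C4a (R), cis to it because of the five-membered ring, and the carbinol carbon C3 (R). The C3 hydroxyl is cis to O5 (a 1,3-relationship across C4) and on the face opposite to the C9b side arm. The fragile elements are the two Z-enamide double bonds (Z to E isomerization by light, radicals, thiols or palladium hydrides), the β-aryloxy ketone linkage C4a–O5 at the ketone oxidation level (retro-oxa-Michael), and ω-haloalkyl amides, which cyclize through the amide oxygen or nitrogen. The real difficulties are the absolute configuration of the all-carbon quaternary centre C9b, two contra-thermodynamic alkenes, telling apart two almost identical acrylamide arms (one needs the three-carbon chain, the other the four-carbon chain), and closing the large ring. The key step exploits that N5 is the only amine nitrogen and lies between two purely methylenic chains: its two N–CH2 bonds are remote from every stereocentre and alkene, so the nitrogen can be inserted last as a single atom between two primary bromides.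

## Logic of the disconnections

30 ⇒ 28. The N5–S and O3–Si bonds are cut. Both groups are silicon-triggered, so one fluoride operation unmasks amine and alcohol. The demand is that the fluoride source must not isomerize the Z-alkenes; neither alkene has a γ-hydrogen, which helps.

28 ⇒ 24 + 25. Both N5–CH2 bonds are cut (propyl side and butyl side). These are the only skeletal bonds of the macrocycle that touch neither a stereocentre nor an alkene, and cutting both turns the macrocycle into an open bis-amide plus a one-nitrogen reagent. The forward step must make the sulfonamide nitrogen outcompete amide N and O, and must favour ring closure over oligomerization. The design of 24 keeps the amide N–H groups free (N-substitution would speed up O-alkylation) and keeps C3 as a silyl ether so that both masking groups leave together.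

24 ⇒ 23 ⇒ 21 + 22, and 21 ⇒ 20. The two C–Br bonds are traced back to C–OH, the cinnamoyl amide C–N bond is cut, and the acid is traced to its ethyl ester. The bromides are too labile to carry, so they are made in the last step before ring closure. The demands are N- over O-acylation of an unprotected amino alcohol and an Appel reaction that leaves C3 (silylated) alone.

20 ⇒ 17 + 18 (through 19). The C8–Cβ bond is cut. The aryl bromide carried from 1 becomes the nucleophile after borylation, and the Z geometry is bought ready-made in 18, so the whole C3 arm arrives in one step. The demand is retention of alkene geometry through the palladium coupling.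

17 ⇒ 15 + 16, and 15 ⇒ 14 ⇒ 13. The C9b-arm amide C–N bond, the ester and the O–Si bond are cut. Putting the four-carbon chain on the C9b arm while the other arm is still a bromide distinguishes the two arms by timing, not by orthogonal esters.

13 ⇒ 12 ⇒ 10 + 11. The C3–H bond is cut back to a ketone, then the Cα=Cβ bond of the C9b arm is cut. The demands are hydride delivery to the face that gives OH cis to O5, and a Z-selective olefination that takes the aldehyde and spares the ketone.

10 ⇒ 8 (through 9). The C4a–O5 bond is cut. The tricycle becomes a monocyclic enone with a single stereocentre; the forward oxa-Michael closure can only give the cis fusion, so C9b controls C4a.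

8 ⇒ 5 + 6 (through 7). The C9b–C4a and C1–C2 bonds are cut (Diels–Alder). This builds the cyclohexenone and the quaternary carbon together from two achiral pieces; the forward step must control the enal face with a catalyst and rely on diene polarization for regiochemistry.

5 ⇒ 4 ⇒ 2 ⇒ 1. The C9b=C1 methylene, the homologating C–C bond and the O–Si bond are cut, leading to 1, in which bromine already marks C8 and the formyl carbon becomes C9b.

## Other disconnections considered

All three alternatives concern how the tricyclic core is made. None closes the macrocycle, so each would still need a ring closure such as the one chosen here.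

Alternative 1: The cut is C4a–O5 in the achiral dienone A2. The forward key step is an intramolecular oxa-Michael addition under a cinchona-derived bifunctional squaramide, in which the phenol oxygen selects one of two enantiotopic β-carbons and gives nitrile A1 with C9b and C4a set together.
- In its favour: A2 is symmetrical and should be reachable from a simple benzylic nitrile by double conjugate addition, Dieckmann condensation, decarboxylation and dehydrogenation. The nitrile is a one-carbon handle that cannot be lost by deformylation. The ring closure is the enantiodetermining event of a well-developed reaction class.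
- Against it here: A1 keeps a C1=C2 enone that must be saturated without touching the aryl bromide. The nitrile must be reduced to the aldehyde in the presence of the C3 carbonyl, which costs redox or protecting steps. Any uncatalysed background cyclization of A2 erodes the enantiomeric purity.
- Comparison: structurally A1 and 10 are the same tricycle at different oxidation levels, so this alternative would replace steps 2–5 only. Mechanistically both form C4a–O5 by the same conjugate addition; in the chosen plan it is merely diastereoselective because C9b already exists. On enantiocontrol the alternative is probably the better founded, and on robustness of the C9b one-carbon unit it is also better. On step economy the chosen plan should be shorter by about three steps.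

Alternative 2: The cut is three arene bonds (C5a–C9a, C6–C7, C8–C9). The forward key step is a [2+2+2] cyclotrimerization of the tethered diyne A4 (C9b ethynyl, C4a silyl alkynyl ether) with alkyne A5, catalysed by the rhodium complex A6, which is RhCl(PPh3)3 and holds monovalent rhodium, giving arene A3.
- In its favour: benzene and dihydrofuran rings form in one catalytic step, and the catalyst A6 is a commercial complex that is easy to handle. The C8 carbon arrives at the aldehyde oxidation level, so no aryl halide chemistry is needed. The cis fusion is guaranteed by the tether.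
- Against it here: C3, C4a and C9b must all be present in A4, so the stereochemical problem is moved to an aliphatic ring with a quaternary ethynyl carbon. Silyl ynol ethers on a hindered secondary alcohol are hard to make and hydrolytically labile. Placing the acetal at C8 and not C7 depends on steric steering by the silyl group. Afterwards the C6 silyl group has to be removed and the C9b ether deprotected and oxidized.
- Comparison: in bonds and rings formed per step the alternative is clearly better than any step of the chosen plan. In orthogonality of the two arm handles (acetal against ether) it is equal. In stereochemical economy and total step count it should be worse, because A4 needs its own long asymmetric synthesis.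

Alternative 3: The cut is C9a–C9 and C5a–C6. The forward key step is an inverse-demand Diels–Alder reaction of the lactone-derived cyclic silyl ketene acetal A8 with methyl coumalate A9, followed by decarboxylation and loss of the silyloxy group, giving arene A7.
- In its favour: it is metal-free. The polarity of the two partners places the ester para to O5 without any directing group. A9 is cheap, and C9b already carries a masked aldehyde.
- Against it here: A8 comes from a cis-fused lactone that already contains C3, C4a and C9b, so the stereocentres must again be made beforehand. The nucleophilic carbon of A8 is neopentylic, which should slow the first bond formation. Aromatization needs heat, which the acetal and the silyl ketene acetal may not tolerate. The C8 ester needs two redox steps to reach the aldehyde.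
- Comparison: on regiocontrol at C8 the alternative is equal or better (no palladium step near a Z-alkene). On arm differentiation (ester against acetal) it is equal. On convergence of stereochemistry with ring construction and on step count the chosen plan should be better.

Key step: step 15

Assumption: the diol in step 4 is used as the enantiomer that shields the enal face leading to the (1S,2S)-adduct 7.

Remark: throughout, the three-carbon chain sits on the cinnamoyl amide and the four-carbon chain on the C9b amide, as the 20-membered ring of 30 requires.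

## Route

Step 1
Reactants: 1 5-bromosalicylaldehyde (5-bromo-2-hydroxybenzaldehyde)
Product: 2 5-bromo-2-(triisopropylsilyloxy)benzaldehyde
Conditions: i-Pr3SiCl, imidazole, DMF, rt
Reagents that add atoms: triisopropylsilyl chloride, CC(C)[Si](Cl)(C(C)C)C(C)C
Why: Imidazole-promoted O-silylation of a phenol; the bulky triisopropylsilyl ether withstands the ylide, aqueous acid and amine catalysis of steps 2–4, discourages the ortho oxygen from closing onto the side chain, and is removable by fluoride exactly when the phenoxide is wanted in step 5.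

Step 2
Reactants: 2 5-bromo-2-(triisopropylsilyloxy)benzaldehyde
Product: 4 2-[5-bromo-2-(triisopropylsilyloxy)phenyl]acetaldehyde, via enol ether 3 (not isolated)
Conditions: Ph3P(CH2OMe)Cl, KOt-Bu, THF, 0 °C; then 4 M HCl, THF, 40 °C
Reagents that add atoms: (methoxymethyl)triphenylphosphonium chloride, COC[P+](c1ccccc1)(c1ccccc1)c1ccccc1.[Cl-]; water, O
Why: Wittig reaction with the methoxymethylene ylide gives enol ether 3 as an E/Z mixture, and acid hydrolysis of 3 in the same flask gives the one-carbon homologated aldehyde. The aryl silyl ether is much more stable to aqueous acid than the enol ether, and 4 is used crude because arylacetaldehydes self-condense.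

Step 3
Reactants: 4 2-[5-bromo-2-(triisopropylsilyloxy)phenyl]acetaldehyde
Product: 5 2-[5-bromo-2-(triisopropylsilyloxy)phenyl]prop-2-enal
Conditions: 37% aq. CH2O, pyrrolidine (10 mol%), EtCO2H (10 mol%), i-PrOH, 45 °C
Reagents that add atoms: formaldehyde, C=O
Why: Amine/carboxylic acid-catalysed Mannich condensation with formaldehyde followed by elimination of the amine (α-methylenation of an aldehyde) gives the 2-aryl acrolein; it is carried on at once because such enals dimerize on storage.

Step 4
Reactants: 5 2-[5-bromo-2-(triisopropylsilyloxy)phenyl]prop-2-enal; 6 (1E)-3-(tert-butyldimethylsilyloxy)-N,N-dimethylbuta-1,3-dien-1-amine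
Product: 8 (1R)-1-[5-bromo-2-(triisopropylsilyloxy)phenyl]-4-oxocyclohex-2-ene-1-carbaldehyde, via cycloadduct 7 (not isolated)
Conditions: tetra(1-naphthyl)-TADDOL (20 mol%, enantiomer giving (1S,2S)-7), toluene, −78 °C; then 1 M HCl, THF, 0 °C
Reagents that add atoms: none
Why: Asymmetric Diels–Alder reaction of a 1-amino-3-siloxy diene with an α-substituted acrolein under hydrogen-bond catalysis: the diol binds the formyl oxygen and shields one enal face, and the amino-bearing diene terminus bonds to the α-carbon (bonds C9b–C4a and C1–C2, formyl endo), which fixes quaternary C9b. Dilute acid then hydrolyses the silyl enol ether and eliminates dimethylamine, so the second stereocentre of 7 is deliberately erased and only C9b is carried into enone 8.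

Step 5
Reactants: 8 (1R)-1-[5-bromo-2-(triisopropylsilyloxy)phenyl]-4-oxocyclohex-2-ene-1-carbaldehyde
Product: 10 (4aR,9bS)-8-bromo-3-oxo-1,2,3,4,4a,9b-hexahydrodibenzofuran-9b-carbaldehyde, via phenol 9 (not isolated)
Conditions: Bu4NF (1.1 equiv), THF, −20 → 0 °C; then AcOH
Reagents that add atoms: none
Why: Fluoride cleaves the aryl silyl ether and the phenoxide of 9 adds to the enone β-carbon in a 5-exo-trig oxa-Michael reaction that forms C4a–O5. The three-atom tether can reach C4a only from the face on which the aryl group sits, so the cis fusion and the 4aR configuration follow from C9b; hemiacetal formation at the formyl group is reversible and drains into the ketone.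

Step 6
Reactants: 10 (4aR,9bS)-8-bromo-3-oxo-1,2,3,4,4a,9b-hexahydrodibenzofuran-9b-carbaldehyde; 11 methyl [bis(2,2,2-trifluoroethoxy)phosphoryl]acetate
Product: 12 methyl (2Z)-3-[(4aR,9bS)-8-bromo-3-oxo-1,2,3,4,4a,9b-hexahydrodibenzofuran-9b-yl]prop-2-enoate
Conditions: KN(SiMe3)2, 18-crown-6, THF, −78 °C
Reagents that add atoms: none
Why: Still–Gennari modification of the Horner–Wadsworth–Emmons reaction: the preformed, weakly basic potassium phosphonate adds to the aldehyde much faster than to the ketone and does not enolize the β-aryloxy ketone at −78 °C. The electron-poor trifluoroethyl phosphonate makes elimination of the kinetic adduct faster than its equilibration, which gives the Z-enoate.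

Step 7
Reactants: 12 methyl (2Z)-3-[(4aR,9bS)-8-bromo-3-oxo-1,2,3,4,4a,9b-hexahydrodibenzofuran-9b-yl]prop-2-enoate
Product: 13 methyl (2Z)-3-[(3R,4aR,9bS)-8-bromo-3-hydroxy-1,2,3,4,4a,9b-hexahydrodibenzofuran-9b-yl]prop-2-enoate
Conditions: LiBH(s-Bu)3 (1.05 equiv), THF, −78 °C; aq. NH4Cl
Reagents that add atoms: none
Why: Ketone reduction under steric approach control: the bulky borohydride should attack C3 from the convex face of the cis-fused bicycle (the face of H-4a, away from the aryl ring), placing the hydroxyl cis to O5 (3R), the sense familiar from related cis-fused hydrodibenzofuran-3-ones. With one equivalent at −78 °C the ketone should be reduced much faster than the β-neopentyl enoate or the ester.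

Step 8
Reactants: 13 methyl (2Z)-3-[(3R,4aR,9bS)-8-bromo-3-hydroxy-1,2,3,4,4a,9b-hexahydrodibenzofuran-9b-yl]prop-2-enoate
Product: 14 methyl (2Z)-3-[(3R,4aR,9bS)-8-bromo-3-(tert-butyldimethylsilyloxy)-1,2,3,4,4a,9b-hexahydrodibenzofuran-9b-yl]prop-2-enoate
Conditions: t-BuMe2SiOTf, 2,6-lutidine, CH2Cl2, −78 → 0 °C
Reagents that add atoms: tert-butyldimethylsilyl trifluoromethanesulfonate, CC(C)(C)[Si](C)(C)OS(=O)(=O)C(F)(F)F
Why: Silylation of a hindered secondary alcohol with the silyl triflate and a non-nucleophilic base; the ether keeps C3–OH out of the Appel reaction of step 14 and later leaves with the same reagent that removes the sulfonyl group.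

Step 9
Reactants: 14 methyl (2Z)-3-[(3R,4aR,9bS)-8-bromo-3-(tert-butyldimethylsilyloxy)-1,2,3,4,4a,9b-hexahydrodibenzofuran-9b-yl]prop-2-enoate
Product: 15 (2Z)-3-[(3R,4aR,9bS)-8-bromo-3-(tert-butyldimethylsilyloxy)-1,2,3,4,4a,9b-hexahydrodibenzofuran-9b-yl]prop-2-enoic acid
Conditions: LiOH, THF/MeOH/H2O, rt; then 1 M HCl to pH 4
Reagents that add atoms: lithium hydroxide, [Li+].[OH-]
Why: Saponification of the methyl ester; the Z-enoate has no γ-hydrogen (C9b is quaternary), so hydroxide cannot deconjugate or isomerize it, and the aryl bromide and silyl ether are inert.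

Step 10
Reactants: 15 (2Z)-3-[(3R,4aR,9bS)-8-bromo-3-(tert-butyldimethylsilyloxy)-1,2,3,4,4a,9b-hexahydrodibenzofuran-9b-yl]prop-2-enoic acid; 16 4-aminobutan-1-ol
Product: 17 (2Z)-3-[(3R,4aR,9bS)-8-bromo-3-(tert-butyldimethylsilyloxy)-1,2,3,4,4a,9b-hexahydrodibenzofuran-9b-yl]-N-(4-hydroxybutyl)prop-2-enamide
Conditions: EDC·HCl, HOBt (0.2 equiv), i-Pr2NEt, CH2Cl2, 0 °C → rt
Reagents that add atoms: none
Why: Carbodiimide/hydroxybenzotriazole amide coupling; the primary amine is acylated far faster than the primary alcohol, so the amino alcohol needs no protection. Installing the four-carbon chain now, while the other arm is still a bromide, differentiates the two arms by timing.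

Step 11
Reactants: 17 (2Z)-3-[(3R,4aR,9bS)-8-bromo-3-(tert-butyldimethylsilyloxy)-1,2,3,4,4a,9b-hexahydrodibenzofuran-9b-yl]-N-(4-hydroxybutyl)prop-2-enamide; 18 ethyl (2Z)-3-iodoprop-2-enoate
Product: 20 ethyl (2Z)-3-[(3R,4aR,9bS)-3-(tert-butyldimethylsilyloxy)-9b-[(1Z)-3-(4-hydroxybutylamino)-3-oxoprop-1-en-1-yl]-1,2,3,4,4a,9b-hexahydrodibenzofuran-8-yl]prop-2-enoate, via arylboronate 19 (not isolated)
Conditions: B2pin2, PdCl2(dppf) (5 mol%), KOAc, dioxane, 85 °C; then 18, aq. K3PO4, 40 °C
Reagents that add atoms: none
Why: Miyaura borylation of the aryl bromide to 19, followed in the same flask by Suzuki–Miyaura coupling with the Z-iodoalkene. Oxidative addition, transmetalation and reductive elimination proceed with retention at the alkenyl carbon, so the Z geometry of 18 is transferred to the cinnamate; free hydroxyl and amide groups are tolerated.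

Step 12
Reactants: 20 ethyl (2Z)-3-[(3R,4aR,9bS)-3-(tert-butyldimethylsilyloxy)-9b-[(1Z)-3-(4-hydroxybutylamino)-3-oxoprop-1-en-1-yl]-1,2,3,4,4a,9b-hexahydrodibenzofuran-8-yl]prop-2-enoate
Product: 21 (2Z)-3-[(3R,4aR,9bS)-3-(tert-butyldimethylsilyloxy)-9b-[(1Z)-3-(4-hydroxybutylamino)-3-oxoprop-1-en-1-yl]-1,2,3,4,4a,9b-hexahydrodibenzofuran-8-yl]prop-2-enoic acid
Conditions: LiOH, THF/H2O, 0 °C → rt; then 1 M HCl to pH 4
Reagents that add atoms: lithium hydroxide, [Li+].[OH-]
Why: Saponification of the ethyl ester at low temperature; the secondary amide is untouched, and the acid is set free at pH 4 to avoid acid-catalysed Z to E isomerization of the cinnamic acid.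

Step 13
Reactants: 21 (2Z)-3-[(3R,4aR,9bS)-3-(tert-butyldimethylsilyloxy)-9b-[(1Z)-3-(4-hydroxybutylamino)-3-oxoprop-1-en-1-yl]-1,2,3,4,4a,9b-hexahydrodibenzofuran-8-yl]prop-2-enoic acid; 22 3-aminopropan-1-ol
Product: 23 (2Z)-3-[(3R,4aR,9bS)-3-(tert-butyldimethylsilyloxy)-8-[(1Z)-3-(3-hydroxypropylamino)-3-oxoprop-1-en-1-yl]-1,2,3,4,4a,9b-hexahydrodibenzofuran-9b-yl]-N-(4-hydroxybutyl)prop-2-enamide
Conditions: EDC·HCl, HOBt (0.2 equiv), i-Pr2NEt, DMF, 0 °C → rt
Reagents that add atoms: none
Why: Second carbodiimide amide coupling, again chemoselective for nitrogen; it places the three-carbon chain on the cinnamoyl arm.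

Step 14
Reactants: 23 (2Z)-3-[(3R,4aR,9bS)-3-(tert-butyldimethylsilyloxy)-8-[(1Z)-3-(3-hydroxypropylamino)-3-oxoprop-1-en-1-yl]-1,2,3,4,4a,9b-hexahydrodibenzofuran-9b-yl]-N-(4-hydroxybutyl)prop-2-enamide
Product: 24 (2Z)-N-(4-bromobutyl)-3-[(3R,4aR,9bS)-8-[(1Z)-3-(3-bromopropylamino)-3-oxoprop-1-en-1-yl]-3-(tert-butyldimethylsilyloxy)-1,2,3,4,4a,9b-hexahydrodibenzofuran-9b-yl]prop-2-enamide
Conditions: CBr4, PPh3, CH2Cl2, 0 °C
Reagents that add atoms: carbon tetrabromide, BrC(Br)(Br)Br
Why: Appel reaction: both primary alcohols are converted into bromides by SN2 attack of bromide on the alkoxyphosphonium ions under neutral conditions, while the C3 oxygen is silylated and the amides are spectators. Compound 24 is filtered through silica and used at once because ω-bromoalkyl amides cyclize on standing.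

Step 15
Reactants: 24 (2Z)-N-(4-bromobutyl)-3-[(3R,4aR,9bS)-8-[(1Z)-3-(3-bromopropylamino)-3-oxoprop-1-en-1-yl]-3-(tert-butyldimethylsilyloxy)-1,2,3,4,4a,9b-hexahydrodibenzofuran-9b-yl]prop-2-enamide; 25 2-(trimethylsilyl)ethanesulfonamide
Product: 28 (3R,4aR,9bS)-configured 20-membered Z,Z-macrocyclic bis-amide carrying 3-O-tert-butyldimethylsilyl and N5-[2-(trimethylsilyl)ethanesulfonyl] groups, via propyl-arm sulfonamide 26 (not isolated), via butyl-arm sulfonamide 27 (not isolated)
Conditions: Cs2CO3 (4 equiv), DMF, 45 °C; 24 and 25 (1:1) added over 12 h, 2 mM final concentration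
Reagents that add atoms: none
Why: Cs2CO3 deprotonates 25 and the sulfonamide anion displaces one primary bromide of 24 by SN2, giving 26 or 27; the resulting secondary sulfonamide is deprotonated in turn and displaces the second bromide intramolecularly. The closest known reaction type is the Richman–Atkins-type synthesis of azamacrocycles from a sulfonamide and an α,ω-dihalide with Cs2CO3 in DMF. One ring is closed, the 20-membered ansa ring, by exo-tet N-alkylation at the bromobutyl carbon of 26 or the bromopropyl carbon of 27; both orders converge on 28, so no selectivity between the two bromides is needed. No stereocentre is formed, and C3, C4a and C9b are remote from the reacting carbons. The selectivity that is needed is N-alkylation of the sulfonamide over alkylation of the amide nitrogen or oxygen atoms; it is secured by the sulfonamide N–H being roughly eight pKa units more acidic than the amide N–H, so that carbonate generates only the sulfonamide anion. Ring closure over oligomerization is favoured by the slow simultaneous addition of 24 and 25 in a 1:1 ratio into a large volume, which keeps the stationary concentration of 26 and 27 low, and by the large, weakly coordinated caesium counter-ion. The competing unimolecular cyclization of the 3-bromopropyl amide through its carbonyl oxygen is held back by the moderate temperature and by using freshly made 24. Neither Z-alkene has a γ-hydrogen and no thiol or phosphine is present, so the alkene geometry is not at risk.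

Step 16
Reactants: 28 (3R,4aR,9bS)-configured 20-membered Z,Z-macrocyclic bis-amide carrying 3-O-tert-butyldimethylsilyl and N5-[2-(trimethylsilyl)ethanesulfonyl] groups
Product: 30 target macrocycle (3R,4aR,9bS; both acrylamides Z; free C3–OH and free N5–H), via alcohol 29 (not isolated)
Conditions: Bu4NF (6 equiv), THF, rt → 60 °C
Reagents that add atoms: none
Why: Fluoride first cleaves the silyl ether (29) and then attacks the trimethylsilyl group of the sulfonamide, whose β-elimination releases ethene and sulfur dioxide and frees N5. The conditions contain no thiol, acid or reductant and neither Z-alkene has a γ-hydrogen, so geometry and stereocentres should be preserved.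

## Compound list

1 | 5-bromosalicylaldehyde (5-bromo-2-hydroxybenzaldehyde) | O=Cc1cc(Br)ccc1O | starting material
2 | 5-bromo-2-(triisopropylsilyloxy)benzaldehyde | O=Cc1cc(Br)ccc1O[Si](C(C)C)(C(C)C)C(C)C | intermediate
3 | [4-bromo-2-(2-methoxyethenyl)phenoxy]triisopropylsilane, E/Z mixture (not isolated) | COC=Cc1cc(Br)ccc1O[Si](C(C)C)(C(C)C)C(C)C | intermediate
4 | 2-[5-bromo-2-(triisopropylsilyloxy)phenyl]acetaldehyde | O=CCc1cc(Br)ccc1O[Si](C(C)C)(C(C)C)C(C)C | intermediate
5 | 2-[5-bromo-2-(triisopropylsilyloxy)phenyl]prop-2-enal | C=C(C=O)c1cc(Br)ccc1O[Si](C(C)C)(C(C)C)C(C)C | intermediate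
6 | (1E)-3-(tert-butyldimethylsilyloxy)-N,N-dimethylbuta-1,3-dien-1-amine | CN(C)/C=C/C(=C)O[Si](C)(C)C(C)(C)C | starting material
7 | (1S,2S)-1-[5-bromo-2-(triisopropylsilyloxy)phenyl]-4-(tert-butyldimethylsilyloxy)-2-(dimethylamino)cyclohex-3-ene-1-carbaldehyde (not isolated) | O=C[C@]1(c2cc(Br)ccc2O[Si](C(C)C)(C(C)C)C(C)C)CCC(O[Si](C)(C)C(C)(C)C)=C[C@@H]1N(C)C | intermediate
8 | (1R)-1-[5-bromo-2-(triisopropylsilyloxy)phenyl]-4-oxocyclohex-2-ene-1-carbaldehyde | O=C[C@]1(c2cc(Br)ccc2O[Si](C(C)C)(C(C)C)C(C)C)CCC(=O)C=C1 | intermediate
9 | (1R)-1-(5-bromo-2-hydroxyphenyl)-4-oxocyclohex-2-ene-1-carbaldehyde, present as its phenoxide (not isolated) | O=C[C@]1(c2cc(Br)ccc2O)CCC(=O)C=C1 | intermediate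
10 | (4aR,9bS)-8-bromo-3-oxo-1,2,3,4,4a,9b-hexahydrodibenzofuran-9b-carbaldehyde | O=C[C@]12CCC(=O)C[C@H]1Oc1ccc(Br)cc12 | intermediate
11 | methyl [bis(2,2,2-trifluoroethoxy)phosphoryl]acetate | COC(=O)CP(=O)(OCC(F)(F)F)OCC(F)(F)F | starting material
12 | methyl (2Z)-3-[(4aR,9bS)-8-bromo-3-oxo-1,2,3,4,4a,9b-hexahydrodibenzofuran-9b-yl]prop-2-enoate | COC(=O)/C=C\[C@]12CCC(=O)C[C@H]1Oc1ccc(Br)cc12 | intermediate
13 | methyl (2Z)-3-[(3R,4aR,9bS)-8-bromo-3-hydroxy-1,2,3,4,4a,9b-hexahydrodibenzofuran-9b-yl]prop-2-enoate | COC(=O)/C=C\[C@]12CC[C@@H](O)C[C@H]1Oc1ccc(Br)cc12 | intermediate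
14 | methyl (2Z)-3-[(3R,4aR,9bS)-8-bromo-3-(tert-butyldimethylsilyloxy)-1,2,3,4,4a,9b-hexahydrodibenzofuran-9b-yl]prop-2-enoate | COC(=O)/C=C\[C@]12CC[C@@H](O[Si](C)(C)C(C)(C)C)C[C@H]1Oc1ccc(Br)cc12 | intermediate
15 | (2Z)-3-[(3R,4aR,9bS)-8-bromo-3-(tert-butyldimethylsilyloxy)-1,2,3,4,4a,9b-hexahydrodibenzofuran-9b-yl]prop-2-enoic acid | OC(=O)/C=C\[C@]12CC[C@@H](O[Si](C)(C)C(C)(C)C)C[C@H]1Oc1ccc(Br)cc12 | intermediate
16 | 4-aminobutan-1-ol | NCCCCO | starting material
17 | (2Z)-3-[(3R,4aR,9bS)-8-bromo-3-(tert-butyldimethylsilyloxy)-1,2,3,4,4a,9b-hexahydrodibenzofuran-9b-yl]-N-(4-hydroxybutyl)prop-2-enamide | O=C(/C=C\[C@]12CC[C@@H](O[Si](C)(C)C(C)(C)C)C[C@H]1Oc1ccc(Br)cc12)NCCCCO | intermediate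
18 | ethyl (2Z)-3-iodoprop-2-enoate | CCOC(=O)/C=C\I | starting material
19 | (2Z)-3-[(3R,4aR,9bS)-3-(tert-butyldimethylsilyloxy)-8-(4,4,5,5-tetramethyl-1,3,2-dioxaborolan-2-yl)-1,2,3,4,4a,9b-hexahydrodibenzofuran-9b-yl]-N-(4-hydroxybutyl)prop-2-enamide (not isolated) | O=C(/C=C\[C@]12CC[C@@H](O[Si](C)(C)C(C)(C)C)C[C@H]1Oc1ccc(cc12)B1OC(C)(C)C(C)(C)O1)NCCCCO | intermediate
20 | ethyl (2Z)-3-[(3R,4aR,9bS)-3-(tert-butyldimethylsilyloxy)-9b-[(1Z)-3-(4-hydroxybutylamino)-3-oxoprop-1-en-1-yl]-1,2,3,4,4a,9b-hexahydrodibenzofuran-8-yl]prop-2-enoate | O=C(/C=C\[C@]12CC[C@@H](O[Si](C)(C)C(C)(C)C)C[C@H]1Oc1ccc(cc12)/C=C\C(=O)OCC)NCCCCO | intermediate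
21 | (2Z)-3-[(3R,4aR,9bS)-3-(tert-butyldimethylsilyloxy)-9b-[(1Z)-3-(4-hydroxybutylamino)-3-oxoprop-1-en-1-yl]-1,2,3,4,4a,9b-hexahydrodibenzofuran-8-yl]prop-2-enoic acid | O=C(/C=C\[C@]12CC[C@@H](O[Si](C)(C)C(C)(C)C)C[C@H]1Oc1ccc(cc12)/C=C\C(=O)O)NCCCCO | intermediate
22 | 3-aminopropan-1-ol | NCCCO | starting material
23 | (2Z)-3-[(3R,4aR,9bS)-3-(tert-butyldimethylsilyloxy)-8-[(1Z)-3-(3-hydroxypropylamino)-3-oxoprop-1-en-1-yl]-1,2,3,4,4a,9b-hexahydrodibenzofuran-9b-yl]-N-(4-hydroxybutyl)prop-2-enamide | O=C(/C=C\[C@]12CC[C@@H](O[Si](C)(C)C(C)(C)C)C[C@H]1Oc1ccc(cc12)/C=C\C(=O)NCCCO)NCCCCO | intermediate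
24 | (2Z)-N-(4-bromobutyl)-3-[(3R,4aR,9bS)-8-[(1Z)-3-(3-bromopropylamino)-3-oxoprop-1-en-1-yl]-3-(tert-butyldimethylsilyloxy)-1,2,3,4,4a,9b-hexahydrodibenzofuran-9b-yl]prop-2-enamide | O=C(/C=C\[C@]12CC[C@@H](O[Si](C)(C)C(C)(C)C)C[C@H]1Oc1ccc(cc12)/C=C\C(=O)NCCCBr)NCCCCBr | intermediate
25 | 2-(trimethylsilyl)ethanesulfonamide | C[Si](C)(C)CCS(N)(=O)=O | starting material
26 | mono-alkylated sulfonamide: cinnamoyl arm N-[3-({[2-(trimethylsilyl)ethyl]sulfonyl}amino)propyl], C9b arm N-(4-bromobutyl) (not isolated) | O=C(/C=C\[C@]12CC[C@@H](O[Si](C)(C)C(C)(C)C)C[C@H]1Oc1ccc(cc12)/C=C\C(=O)NCCCNS(=O)(=O)CC[Si](C)(C)C)NCCCCBr | intermediate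
27 | mono-alkylated sulfonamide: C9b arm N-[4-({[2-(trimethylsilyl)ethyl]sulfonyl}amino)butyl], cinnamoyl arm N-(3-bromopropyl) (not isolated) | O=C(/C=C\[C@]12CC[C@@H](O[Si](C)(C)C(C)(C)C)C[C@H]1Oc1ccc(cc12)/C=C\C(=O)NCCCBr)NCCCCNS(=O)(=O)CC[Si](C)(C)C | intermediate
28 | (3R,4aR,9bS)-configured 20-membered Z,Z-macrocyclic bis-amide with 3-O-tert-butyldimethylsilyl and N5-[2-(trimethylsilyl)ethanesulfonyl] groups | O=C1/C=C\[C@]23CC[C@@H](O[Si](C)(C)C(C)(C)C)C[C@H]2Oc2ccc(cc23)/C=C\C(=O)NCCCN(S(=O)(=O)CC[Si](C)(C)C)CCCCN1 | intermediate
29 | N5-[2-(trimethylsilyl)ethanesulfonyl] macrocycle with free C3–OH (not isolated) | O=C1/C=C\[C@]23CC[C@@H](O)C[C@H]2Oc2ccc(cc23)/C=C\C(=O)NCCCN(S(=O)(=O)CC[Si](C)(C)C)CCCCN1 | intermediate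
30 | target: (3R,4aR,9bS)-3-hydroxy-1,2,3,4,4a,9b-hexahydrodibenzofuran bridged from C9b to C8 by (Z)-CH=CH–CO–NH(CH2)4NH(CH2)3NH–CO–CH=CH-(Z) | O=C1/C=C\[C@]23CC[C@@H](O)C[C@H]2Oc2ccc(cc23)/C=C\C(=O)NCCCNCCCCN1 | target

## Step count and least certain steps

Total step count: 16. Longest linear sequence: 16 steps (1 → 30); all other components are purchased.

Step 15 (key step). The most likely failure is oligomerization or premature consumption of a bromide. The first N-alkylation is bimolecular and is slowed by the dilution that the ring closure needs, whereas cyclization of the 3-bromopropyl amide through its carbonyl oxygen (and of the 4-bromobutyl amide through nitrogen) is unimolecular and is not slowed. Fallback: the first N5–C bond is made before the chains are attached, so that only one intramolecular alkylation remains. Setting out from 21, amide coupling with N-(3-aminopropyl)-2-(trimethylsilyl)ethanesulfonamide F1 (from propane-1,3-diamine in excess and 2-(trimethylsilyl)ethanesulfonyl chloride) would give the hydroxybutyl amide sulfonamide F2. Appel bromination of its single primary alcohol leads to 26, which contains no 3-bromopropyl amide and closes under Cs2CO3 in dilute DMF to 28.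

Step 4. The most likely failure is poor facial discrimination or a sluggish cycloaddition, because the ortho-silyloxy aryl group is twisted out of conjugation and crowds the hydrogen-bonded formyl group. Fallback: the chirality is moved from the catalyst to the diene. 4-Methoxybut-3-en-2-one and (2S,5S)-2,5-diphenylpyrrolidine would give the vinylogous amide F3; KN(SiMe3)2 and t-BuMe2SiCl convert it into the auxiliary diene F4. Uncatalysed cycloaddition of F4 with 5 gives the cycloadduct F5, and the acid treatment of step 4 releases the auxiliary and returns to 8. The auxiliary enantiomer is chosen by the same criterion as the catalyst.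

Step 7. The most likely failure is hydride delivery to the wrong face or poor facial selectivity, because C3 is far from the ring fusion and the two half-chair conformers of the cyclohexanone present opposite faces to a bulky reagent. Fallback: the configuration is set by substitution instead of addition. Setting out from 12, the 3S alcohol F6 (separated from the mixture, or made on purpose with whichever hydride favours it) is inverted by Mitsunobu esterification with 4-nitrobenzoic acid to the 3R ester F7, and methanolysis (K2CO3, MeOH) returns to 13.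

Step 11. The most likely failure is loss of alkene geometry during the coupling (isomerization of 18 or of the product by palladium hydride species), or protodeboronation of the electron-rich boronate 19. Fallback: the arm is built by olefination instead of coupling. Setting out from 17, palladium-catalysed reductive carbonylation (Pd(OAc)2, di(1-adamantyl)-n-butylphosphine, CO/H2, TMEDA, toluene) would give the aryl aldehyde F8. Z-selective Horner–Wadsworth–Emmons reaction with the preformed sodium salt of ethyl (diphenoxyphosphoryl)acetate (NaH, THF, −78 °C) returns to 20.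

Step 14. The most likely failure is cyclization of the activated 3-hydroxypropyl amide through the amide oxygen at the alkoxyphosphonium stage, or of the bromide during concentration. Fallback: activation as sulfonate followed by halide exchange. Setting out from 23, MeSO2Cl/Et3N at −20 °C would give the bis-methanesulfonate F9, and LiBr in acetone at room temperature returns to 24.

## Further compounds

F1 | step 15 | N-(3-aminopropyl)-2-(trimethylsilyl)ethanesulfonamide | C[Si](C)(C)CCS(=O)(=O)NCCCN
F2 | step 15 | Z,Z-bis-amide with C9b arm N-(4-hydroxybutyl), cinnamoyl arm N-[3-({[2-(trimethylsilyl)ethyl]sulfonyl}amino)propyl] and C3 tert-butyldimethylsilyl ether | O=C(/C=C\[C@]12CC[C@@H](O[Si](C)(C)C(C)(C)C)C[C@H]1Oc1ccc(cc12)/C=C\C(=O)NCCCNS(=O)(=O)CC[Si](C)(C)C)NCCCCO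
F3 | step 4 | (3E)-4-[(2S,5S)-2,5-diphenylpyrrolidin-1-yl]but-3-en-2-one | CC(=O)/C=C/N1[C@H](c2ccccc2)CC[C@H]1c1ccccc1
F4 | step 4 | (2S,5S)-1-[(1E)-3-(tert-butyldimethylsilyloxy)buta-1,3-dien-1-yl]-2,5-diphenylpyrrolidine | C=C(O[Si](C)(C)C(C)(C)C)/C=C/N1[C@H](c2ccccc2)CC[C@H]1c1ccccc1
F5 | step 4 | (1S,2S)-1-[5-bromo-2-(triisopropylsilyloxy)phenyl]-4-(tert-butyldimethylsilyloxy)-2-[(2S,5S)-2,5-diphenylpyrrolidin-1-yl]cyclohex-3-ene-1-carbaldehyde | O=C[C@]1(c2cc(Br)ccc2O[Si](C(C)C)(C(C)C)C(C)C)CCC(O[Si](C)(C)C(C)(C)C)=C[C@@H]1N1[C@H](c2ccccc2)CC[C@H]1c1ccccc1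
F6 | step 7 | methyl (2Z)-3-[(3S,4aR,9bS)-8-bromo-3-hydroxy-1,2,3,4,4a,9b-hexahydrodibenzofuran-9b-yl]prop-2-enoate | COC(=O)/C=C\[C@]12CC[C@H](O)C[C@H]1Oc1ccc(Br)cc12
F7 | step 7 | (3R,4aR,9bS)-8-bromo-9b-[(1Z)-3-methoxy-3-oxoprop-1-en-1-yl]-1,2,3,4,4a,9b-hexahydrodibenzofuran-3-yl 4-nitrobenzoate | COC(=O)/C=C\[C@]12CC[C@@H](OC(=O)c3ccc(cc3)[N+](=O)[O-])C[C@H]1Oc1ccc(Br)cc12
F8 | step 11 | (2Z)-3-[(3R,4aR,9bS)-3-(tert-butyldimethylsilyloxy)-8-formyl-1,2,3,4,4a,9b-hexahydrodibenzofuran-9b-yl]-N-(4-hydroxybutyl)prop-2-enamide | O=C(/C=C\[C@]12CC[C@@H](O[Si](C)(C)C(C)(C)C)C[C@H]1Oc1ccc(C=O)cc12)NCCCCO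
F9 | step 14 | bis-methanesulfonate of diol 23 | O=C(/C=C\[C@]12CC[C@@H](O[Si](C)(C)C(C)(C)C)C[C@H]1Oc1ccc(cc12)/C=C\C(=O)NCCCOS(C)(=O)=O)NCCCCOS(C)(=O)=O
A1 | alternative 1 | cis-8-bromo-3-oxo-3,4,4a,9b-tetrahydrodibenzofuran-9b-carbonitrile (4aR,9b configuration as in the target series) | N#C[C@]23C=CC(=O)C[C@H]2Oc2ccc(Br)cc23
A2 | alternative 1 | 1-(5-bromo-2-hydroxyphenyl)-4-oxocyclohexa-2,5-diene-1-carbonitrile | N#CC1(C=CC(=O)C=C1)c1cc(Br)ccc1O
A3 | alternative 2 | cis-3-(tert-butyldimethylsilyloxy)-8-(diethoxymethyl)-9b-[(4-methoxybenzyloxy)methyl]-6-(trimethylsilyl)-1,2,3,4,4a,9b-hexahydrodibenzofuran | COc1ccc(COC[C@]23CC[C@@H](O[Si](C)(C)C(C)(C)C)C[C@H]2Oc2c([Si](C)(C)C)cc(cc23)C(OCC)OCC)cc1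
A4 | alternative 2 | cyclohexane diyne: 1-ethynyl-1-[(4-methoxybenzyloxy)methyl]-4-(tert-butyldimethylsilyloxy)-2-[(trimethylsilyl)ethynyloxy]cyclohexane, configured as in A3 | COc1ccc(COC[C@]2(C#C)CC[C@@H](O[Si](C)(C)C(C)(C)C)C[C@H]2OC#C[Si](C)(C)C)cc1
A5 | alternative 2 | 3,3-diethoxyprop-1-yne | C#CC(OCC)OCC
A6 | alternative 2 | chlorotris(triphenylphosphine)rhodium, RhCl(PPh3)3 | Cl[Rh](P(c1ccccc1)(c1ccccc1)c1ccccc1)(P(c1ccccc1)(c1ccccc1)c1ccccc1)P(c1ccccc1)(c1ccccc1)c1ccccc1
A7 | alternative 3 | methyl cis-3-(tert-butyldimethylsilyloxy)-9b-(dimethoxymethyl)-1,2,3,4,4a,9b-hexahydrodibenzofuran-8-carboxylate | COC(OC)[C@]23CC[C@@H](O[Si](C)(C)C(C)(C)C)C[C@H]2Oc2ccc(cc23)C(=O)OC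
A8 | alternative 3 | cis-fused cyclic silyl ketene acetal: 6-(tert-butyldimethylsilyloxy)-3a-(dimethoxymethyl)-2-(trimethylsilyloxy)-3a,4,5,6,7,7a-hexahydrobenzofuran, configured as in A7 | COC(OC)[C@]12CC[C@@H](O[Si](C)(C)C(C)(C)C)C[C@H]1OC(O[Si](C)(C)C)=C2
A9 | alternative 3 | methyl coumalate (methyl 2-oxo-2H-pyran-5-carboxylate) | COC(=O)C1=COC(=O)C=C1
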